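In the early part of larch, enzyme turns starting material and second substrate into target, and target climbs by a fraction Fe = 0.130 h⁻¹ of the charge per hour. Second substrate then turns target into over-reaction product.

all flasks: starting material 0.10 M; free enzyme 0.02 mol%
- larch: second substrate 4 equiv; temperature 5 °C; the very flask that is asked about, followed so far
- cedar: second substrate 4 equiv; temperature 11 °C; run made earlier
- flask: second substrate 4.00 equiv; temperature 5 °C; time 4.0 h
- larch (time / h: target / %, starting material / %): 0.200: 2.6, 95.8; 0.667: 8.5, 87.7; 1.00: 10.8, 81.7; 1.50: 13.1, 73.6; 2.50: 16.4, 59.8; 3.00: 16.7, 54.3; 4.00: 16.4, 44.2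
- cedar (time / h: target / %, starting material / %): 0.200: 2.7, 95.1; 0.667: 9.2, 83.6; 1.00: 10.2, 77.9; 1.50: 12.5, 69.0; 2.50: 12.6, 54.7; 3.00: 11.3, 47.5; 4.00: 10.0, 37.2

(readings scatter by 0.5 percentage points)
- west: at 4.0 h raise the temperature by 20 K, then wait 2.0 h
- north: at 4.0 h add free enzyme, 100% of the amount charged, then wait 2.0 h
- north-west: change nothing and wait 2.0 h more
- south-west: at 4.0 h add second substrate, 100% of the amount charged, then wait 2.0 h
- in percentages every species weighs as the starting material in it: one idle adduct counts as two
- for target the idle adduct is counted in
- additions leave the volume as it is
- the analysis behind the earlier runs scatters by 0.5 percentage points, standard deviation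
- reactions considered so far: second substrate + target -> over-reaction product; free enzyme -> unfolded enzyme; starting material + free enzyme <-> starting complex; ternary complex -> free enzyme + target; second substrate + starting complex <-> ternary complex; starting material + target <-> idle adduct
- in an amount of target, one idle adduct counts as one target
- target, in percent of the starting material first charged, at 4.0 h
- which option adds most target ("none" when 2 percentage points or less is all one gets) (west / north / north-west / south-west / none)
- target present, in percent of the starting material first charged, after west
- target present, in percent of the starting material first charged, after south-west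

First, how much does the rate of forming target follow starting material? Late in larch, starting material falls at F = 0.101 h⁻¹, which you take as target formed. The rate has sunk less than starting material has, so you read it as going with starting material to the power n = 0.326, an estimate that carries the scatter of these readings.

Second, what holds target level? Larch reads 16.7%, then 16.4%, so you put loss equal to formation. That gives, as a reading from larch, the pseudo-first-order loss constant κ = 0.616 h⁻¹. Call the ceiling C = F/κ, the target level at which loss equals formation: 16.4% now. With C and κ held, the gap between target and C shrinks over a time t by the factor exp(−κt), here 0.292 over 2.0 h.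

Third, which option lifts C? For larch you reckon that north gives twice the rate, so C = 32.8% and target reaches 28.0%. Now go round once more: that pace gives, in your reckoning, a mean starting material of 24.0%, which brings C down to 26.9% and target to 23.8%. The gain of 7.4 percentage points clears the margin. Cedar, run hotter, has a highest reading of 12.6%, lower than the 16.7% of larch, and second substrate is a partner in the loss step, so your choice is north, with 16.4% now, as read in larch.

The forecast gave 16.5% now, 3.5% after west, 9% after south-west and none as best, holding that “Extra enzyme speeds formation, but the peak passes by about 6 h”.

The flask gives 16.8% now, 0.0245% after west and 9.88% after south-west. Best is north, which adds 5.8 points and reaches 22.6%.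

    second substrate + target → over-reaction product (k = 8.20 × 10⁻⁴ M⁻¹ s⁻¹, Ea = 49.0 kJ mol⁻¹)
    free enzyme → unfolded enzyme (k = 9.40 × 10⁻⁶ s⁻¹, Ea = 199 kJ mol⁻¹)
    starting material + free enzyme ⇌ starting complex (K = 110 M⁻¹, k = 520 M⁻¹ s⁻¹, Ea = 41.0 kJ mol⁻¹, ΔH = −86.0 kJ mol⁻¹)
    ternary complex → free enzyme + target (k = 0.720 s⁻¹, Ea = 70.0 kJ mol⁻¹)
    second substrate + starting complex ⇌ ternary complex (K = 1.10 M⁻¹, k = 41.0 M⁻¹ s⁻¹, Ea = 46.0 kJ mol⁻¹, ΔH = −36.0 kJ mol⁻¹)
    starting material + target ⇌ idle adduct, settled at all times (K = 8.20 M⁻¹, ΔH = −55.0 kJ mol⁻¹)
    (constants at 5 °C)

Take the neighbour, the same flask left unchanged and read at 6.00 h. Reckoned at the rate F, its mean starting material over those 2.0 h is 34.1%. The ceiling C then sinks from 16.4% to 15.1%, and target, closing the gap by the same factor, comes to 15.5%. That neighbour stands at 15.1% target, with over-reaction product at 56.9%.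

The numbers in the tables stem from a simulated flask from invented constants.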